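I started with the easy step, adding up the last reading of the red run: 24.7% of target and 76.3% of starting material make 101%. Within the scatter, then, the catalyst forms hold little in the red run, so I took the same for the flask and asked how much starting material goes in 4.0 h.

in all of them: added ligand 2.5 mM

| charge | starting material | coupling partner | free catalyst | remark | time |
|---|---|---|---|---|---|
| green | 0.24 M | 0.95 equiv | 0.61 mol% | run made earlier |  |
| grey | 0.98 M | 0.95 equiv | 0.61 mol% | run made earlier |  |
| red | 0.49 M | 0.95 equiv | 0.3 mol% | run made earlier |  |
| flask | 0.49 M | 0.950 equiv | 0.61 mol% |  | 4.0 h |

| run | time / h | target / % | starting material / % |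
|---|---|---|---|
| green | 0.667 | 6.5 | 94.0 |
| green | 1.33 | 13.8 | 84.2 |
| green | 2.00 | 17.9 | 79.5 |
| green | 2.50 | 23.0 | 75.6 |
| green | 3.00 | 28.6 | 70.8 |
| grey | 0.250 | 6.4 | 94.5 |
| grey | 0.833 | 20.1 | 79.1 |
| grey | 1.33 | 31.6 | 68.4 |
| grey | 2.50 | 54.6 | 47.2 |
| grey | 3.00 | 61.6 | 38.4 |
| red | 0.250 | 2.6 | 98.0 |
| red | 0.500 | 4.9 | 95.0 |
| red | 0.833 | 6.2 | 92.3 |
| red | 1.50 | 12.2 | 86.4 |
| red | 3.00 | 24.7 | 76.3 |

(standard deviation of a reading: 1 percentage point)

1. target present at 4.0 h, in percent of the starting material charged
2. starting material present at 4.0 h, in percent of the starting material charged

- what was read earlier has a scatter of 1 percentage point, one standard deviation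
- steps under discussion: starting material + free catalyst -> catalyst intermediate A; coupling partner + catalyst intermediate A <-> catalyst intermediate B; catalyst intermediate B -> released group + catalyst intermediate C; catalyst intermediate C -> free catalyst + target; free catalyst + added ligand <-> idle complex

The red run shares the flask's starting concentration but not its loading, so I compared them by catalyst dose. Loading times time in the flask, divided by loading times time at the last red reading, came to 2.71, and I call this the dose ratio.

With the main step by itself, a straight line, each dose removes the same amount, so red's loss of 23.7% became 64.2%, leaving 35.8%. I then added the fall of the reagents, among them the coupling partner, the limiting reagent at 0.950 equiv. Each dose now takes the same fraction of what is left, so red's 76.3% raised to the dose ratio gave 48.0%.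

Last came the ligand: the flask's loading is twice red's at the same ligand charge, so a dose counted from the red run might not carry over exactly. The green and grey runs have the flask's loading and ligand, and the geometric mean of their concentrations, 0.485 M, lies close to the flask's. The geometric mean of their decline rates, carried to 4.0 h, left 46.5%, a correction of 1.6 percentage points. I committed to that much starting material and 53.5% of target.

The forecast stood at 58% of target and 42% of starting material, reasoning that “The flask has red's concentration and twice its catalyst, so 4 h in the flask corresponds to about 8 h of red.” It used the same dose, but its starting material came out lower than mine.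

The flask gave 55.6% of target and 44.0% of starting material.

    starting material + free catalyst → catalyst intermediate A (k = 246 /M/h)
    coupling partner + catalyst intermediate A ⇌ catalyst intermediate B (K = 6.10 /M, k = 354 /M/h)
    catalyst intermediate B → released group + catalyst intermediate C (k = 101 /h)
    catalyst intermediate C → free catalyst + target (k = 277 /h)
    free catalyst + added ligand ⇌ idle complex (K = 150 /M, k = 412 /M/h)

In the flask at 4.00 h, free catalyst with added ligand and the idle complex relax towards each other, by this step alone and both ways together, with a half-life of 0.172 h, far shorter than the 4.0 h of the run, and at that time the idle complex holds 9.97% of the catalyst, against 9.34% in the neighbour flask with 0.15 mol% of free catalyst. Measured against the last red reading, the logarithmic fall of starting material in the flask comes to 3.04 against the dose ratio of 2.71, and that ratio scaled to the neighbour, 0.667, turns red's 76.3% into 83.5%, where the neighbour flask stands at 83.3%.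

Readings and results are calculated for substances that don't exist, and the scatter is random.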